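**Plan**
- Retrosynthesis: the C5 O–methyl bond is cut first, then the C5–allyl bond (back to a 5,6-dione), then the bonds C2–C3 and O1–C2 of the dihydrofuran ring in one operation.
- Feature used: in benzofuran numbering O1, C7a, C3a and C3 (with its methyl) are the four atoms of an ortho-quinone methide of a 4,5-dioxygenated phenol. C2 with its trimethoxyphenyl group is one carbon that can arrive as a benzylic sulfonium ylide and bond to both ends.
- Forward: the carbocycle (ring A) is bought as an arene and the furan ring (ring B) closes in step 6. Ring A is then taken to the catechol, the ortho-quinone, the C5 allyl carbinol and its methyl ether.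
- Stereochemistry: C2 comes from the ylide face fixed by (2S,5S)-2,5-dimethylthiolane and C3 is set trans to it in the same step. C5 comes from a chiral-diol-catalysed allylboration (reagent control).

Key step: step 6

Remark: the transition state proposed for step 9 rests on a working model (closed chair, boron on the C4–H side of the C5 carbonyl), not on precedent with quinones; the diol enantiomer that leads to 5R is assigned by a test reaction.

**Step 1**
Reactants: 1 3,4-bis(benzyloxy)benzaldehyde
Product: 3 3,4-bis(benzyloxy)phenol, via aryl formate 2 (not isolated)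
Conditions: mCPBA (1.3 equiv), CH2Cl2, 0 °C to rt; then MeOH, K2CO3 (0.1 equiv), rt
Reagents that add atoms: 3-chloroperoxybenzoic acid (mCPBA), O=C(OO)c1cccc(Cl)c1
Why: Baeyer–Villiger (Dakin-type) oxidation in which the electron-rich aryl group migrates to oxygen to give formate 2, which is methanolysed to the phenol; this is the usual way to this phenol.

**Step 2**
Reactants: 3 3,4-bis(benzyloxy)phenol; 4 acetaldehyde
Product: 6 rac-4,5-bis(benzyloxy)-2-[1-(4-methylphenyl)sulfonylethyl]phenol, via benzylic carbinol 5 (not isolated)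
Conditions: p-TolSO2Na (1.5 equiv), MeCHO (3 equiv), HCO2H/H2O 1:1, rt, closed flask
Reagents that add atoms: sodium 4-methylbenzenesulfinate, Cc1ccc(cc1)S(=O)[O-].[Na+]
Why: Acid-catalysed Friedel–Crafts hydroxyalkylation ortho to the hydroxyl and para to the 3-benzyloxy group gives carbinol 5, which ionises and is captured at sulfur by the sulfinate (the known three-component sulfone synthesis of electron-rich phenols); the new centre is racemic and is erased in step 6.

**Step 3**
Reactants: 7 (2R,5R)-hexane-2,5-diol
Product: 8 (2R,5R)-hexane-2,5-diyl dimethanesulfonate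
Conditions: MsCl (2.4 equiv), Et3N (3 equiv), CH2Cl2, −20 to 0 °C
Reagents that add atoms: methanesulfonyl chloride, CS(=O)(=O)Cl
Why: O-Sulfonylation (mesylation) of both secondary alcohols with retention at carbon.

**Step 4**
Reactants: 8 (2R,5R)-hexane-2,5-diyl dimethanesulfonate
Product: 9 (2S,5S)-2,5-dimethylthiolane
Conditions: Na2S·9H2O (1.2 equiv), DMSO, rt; isolated by extraction into pentane and distillation
Reagents that add atoms: sodium sulfide, [Na+].[Na+].[S-2]
Why: Double SN2 displacement by sulfide (intermolecular, then 5-exo-tet), each with inversion, turns the (2R,5R)-dimesylate into the (2S,5S)-thiolane.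

**Step 5**
Reactants: 9 (2S,5S)-2,5-dimethylthiolane; 10 3,4,5-trimethoxybenzyl bromide
Product: 11 (2S,5S)-2,5-dimethyl-1-(3,4,5-trimethoxybenzyl)thiolan-1-ium tetrafluoroborate
Conditions: AgBF4 (1.05 equiv), CH2Cl2, 0 °C to rt, dark; filtered, salt crystallised from CH2Cl2/Et2O
Reagents that add atoms: silver tetrafluoroborate, [Ag+].F[B-](F)(F)F
Why: Silver-assisted SN2 S-benzylation of the hindered sulfide; the two sulfur lone pairs are equivalent by C2 symmetry so a single salt forms, and the non-nucleophilic counter-ion prevents reversal of the alkylation.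

**Step 6**
Reactants: 6 rac-4,5-bis(benzyloxy)-2-[1-(4-methylphenyl)sulfonylethyl]phenol; 11 (2S,5S)-2,5-dimethyl-1-(3,4,5-trimethoxybenzyl)thiolan-1-ium tetrafluoroborate
Product: 15 (2S,3S)-5,6-bis(benzyloxy)-3-methyl-2-(3,4,5-trimethoxyphenyl)-2,3-dihydro-1-benzofuran, via ortho-quinone methide 12 (not isolated), via sulfonium ylide 13 (not isolated), via phenoxide betaine 14 (not isolated)
Conditions: Cs2CO3 (3 equiv), MeCN/CH2Cl2 1:1, −20 °C to rt; 6 added slowly to 11 (1.5 equiv) and the base
Reagents that add atoms: none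
Why: Cs2CO3 deprotonates the phenol of 6, which expels p-toluenesulfinate to give the (E)-ortho-quinone methide 12, and deprotonates 11 at the benzylic carbon to give the semistabilised ylide 13; the ylide carbon adds to the exocyclic carbon of 12 (C2–C3 bond, with rearomatisation) to give betaine 14, whose phenoxide then displaces the sulfide at C2 (O1–C2 bond). The closest known reaction type is the formal [4+1] annulation of ortho-quinone methides released from 2-(1-tosylalkyl)phenols with sulfonium ylides, which gives trans-2,3-dihydrobenzofurans. The dihydrofuran ring closes in a 5-exo-tet substitution with inversion at C2. C2 is controlled by the C2-symmetric thiolane: the ylide aryl group lies on the side of the sulfur lone pair and the ring methyl cis to the ylide carbon blocks one face, so bond formation followed by inversion should give 2S from the (2S,5S)-sulfide (the descriptor is opposite to that of an epoxide carbon made through the same ylide face, because here the aryl group outranks C3). C3 follows C2, since the approach that keeps the ylide aryl group away from the methyl of the (E)-quinone methide leads to the betaine that closes to the trans ring, hence 3S. The step needs C- over O-alkylation and capture of 12 before it tautomerises to the vinylphenol or dimerises; the two benzyloxy donors stabilise 12, the ylide is kept in excess by slow addition of 6, and the carbonate base is too mild to promote ylide rearrangement.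

**Step 7**
Reactants: 15 (2S,3S)-5,6-bis(benzyloxy)-3-methyl-2-(3,4,5-trimethoxyphenyl)-2,3-dihydro-1-benzofuran
Product: 16 (2S,3S)-3-methyl-2-(3,4,5-trimethoxyphenyl)-2,3-dihydro-1-benzofuran-5,6-diol
Conditions: H2 (1 atm), 10% Pd/C, EtOAc, rt; filtered and concentrated under argon
Reagents that add atoms: none
Why: Hydrogenolysis of the two aryl benzyl ethers; the hindered, ring-bound benzylic C2–O1 bond is expected to survive in neutral EtOAc at one atmosphere, and no stereocentre is touched.

**Step 8**
Reactants: 16 (2S,3S)-3-methyl-2-(3,4,5-trimethoxyphenyl)-2,3-dihydro-1-benzofuran-5,6-diol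
Product: 17 (2S,3S)-3-methyl-2-(3,4,5-trimethoxyphenyl)-2,3-dihydro-1-benzofuran-5,6-dione
Conditions: Ag2O (3 equiv), MgSO4, Et2O, 0 °C, dark; filtered through Celite and used at once
Reagents that add atoms: none
Why: Two-electron oxidation of a catechol to the ortho-quinone by Ag2O under neutral, dry conditions, which avoid acid- or base-catalysed tautomerisation through C3–H; the quinone is a vinylogous ester of O1 and should be stable enough to carry forward cold.

**Step 9**
Reactants: 17 (2S,3S)-3-methyl-2-(3,4,5-trimethoxyphenyl)-2,3-dihydro-1-benzofuran-5,6-dione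
Product: 19 (2S,3S,5R)-5-hydroxy-3-methyl-5-(prop-2-en-1-yl)-2-(3,4,5-trimethoxyphenyl)-2,3-dihydro-1-benzofuran-6(5H)-one, via borate ester 18 (not isolated)
Conditions: allylB(Oi-Pr)2 (1.5 equiv, freshly made from B(Oi-Pr)3 and allylMgBr), 3,3'-dibromo-1,1'-bi-2-naphthol (15 mol %, enantiomer chosen to give 19), PhCF3/PhMe 3:1, −35 °C; then pH 7 buffer
Reagents that add atoms: allyldiisopropoxyborane, C=CCB(OC(C)C)OC(C)C
Why: Proposed new method: exchange of one isopropoxy group for the chiral diol should give a more Lewis-acidic boronate that transfers allyl to the C5 carbonyl through a closed six-membered chair transition state, which excludes conjugate addition and electron-transfer reduction of the quinone; only C5 should react because the C6 carbonyl is deactivated as a vinylogous ester of O1, and the new C5 centre is set by the catalyst because C2 and C3 are too remote to bias the flat quinone; the closest known reaction types are the chiral-diol-catalysed asymmetric allylboration of aryl and alkenyl ketones and the uncatalysed 1,2-allylation of ortho-quinones and other 1,2-diones by allylboron and allylindium reagents.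

**Step 10**
Reactants: 19 (2S,3S,5R)-5-hydroxy-3-methyl-5-(prop-2-en-1-yl)-2-(3,4,5-trimethoxyphenyl)-2,3-dihydro-1-benzofuran-6(5H)-one
Product: 20 (2S,3S,5R)-5-methoxy-3-methyl-5-(prop-2-en-1-yl)-2-(3,4,5-trimethoxyphenyl)-2,3-dihydro-1-benzofuran-6(5H)-one
Conditions: MeI (large excess), Ag2O (5 equiv), 4 Å molecular sieves, CH2Cl2, rt to 35 °C, dark; purified below 40 °C
Reagents that add atoms: iodomethane, CI
Why: Purdie methylation, a silver-assisted SN2 reaction of iodomethane with the α-ketol hydroxyl under neutral conditions, which avoids the free alkoxide that could trigger an anionic oxy-Cope shift of the allyl group; C5 is not touched and the mild temperature spares the dienone from Cope and retro-Claisen shifts.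

**Compound list**
1 | 3,4-bis(benzyloxy)benzaldehyde | O=Cc1ccc(OCc2ccccc2)c(OCc2ccccc2)c1 | starting material
2 | 3,4-bis(benzyloxy)phenyl formate (not isolated) | O=COc1ccc(OCc2ccccc2)c(OCc2ccccc2)c1 | intermediate
3 | 3,4-bis(benzyloxy)phenol | Oc1ccc(OCc2ccccc2)c(OCc2ccccc2)c1 | intermediate
4 | acetaldehyde | CC=O | starting material
5 | rac-4,5-bis(benzyloxy)-2-(1-hydroxyethyl)phenol (not isolated) | CC(O)c1cc(OCc2ccccc2)c(OCc2ccccc2)cc1O | intermediate
6 | rac-4,5-bis(benzyloxy)-2-[1-(4-methylphenyl)sulfonylethyl]phenol | CC(c1cc(OCc2ccccc2)c(OCc2ccccc2)cc1O)S(=O)(=O)c1ccc(C)cc1 | intermediate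
7 | (2R,5R)-hexane-2,5-diol | C[C@@H](O)CC[C@@H](C)O | starting material
8 | (2R,5R)-hexane-2,5-diyl dimethanesulfonate | C[C@@H](OS(C)(=O)=O)CC[C@@H](C)OS(C)(=O)=O | intermediate
9 | (2S,5S)-2,5-dimethylthiolane | C[C@H]1CC[C@H](C)S1 | intermediate
10 | 3,4,5-trimethoxybenzyl bromide (5-(bromomethyl)-1,2,3-trimethoxybenzene) | COc1cc(CBr)cc(OC)c1OC | starting material
11 | (2S,5S)-2,5-dimethyl-1-(3,4,5-trimethoxybenzyl)thiolan-1-ium tetrafluoroborate | C[C@H]1CC[C@H](C)[S+]1Cc1cc(OC)c(OC)c(OC)c1.F[B-](F)(F)F | intermediate
12 | (6E)-3,4-bis(benzyloxy)-6-ethylidenecyclohexa-2,4-dien-1-one (ortho-quinone methide, not isolated) | C/C=C1\C=C(OCc2ccccc2)C(OCc2ccccc2)=CC1=O | intermediate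
13 | (2S,5S)-2,5-dimethylthiolan-1-ium-1-yl (3,4,5-trimethoxyphenyl)methanide (sulfonium ylide, not isolated) | C[C@H]1CC[C@H](C)[S+]1[CH-]c1cc(OC)c(OC)c(OC)c1 | intermediate
14 | 4,5-bis(benzyloxy)-2-[(1R,2S)-1-[(2S,5S)-2,5-dimethylthiolan-1-ium-1-yl]-1-(3,4,5-trimethoxyphenyl)propan-2-yl]phenolate (betaine, not isolated) | C[C@@H](c1cc(OCc2ccccc2)c(OCc2ccccc2)cc1[O-])[C@@H]([S+]1[C@@H](C)CC[C@@H]1C)c1cc(OC)c(OC)c(OC)c1 | intermediate
15 | (2S,3S)-5,6-bis(benzyloxy)-3-methyl-2-(3,4,5-trimethoxyphenyl)-2,3-dihydro-1-benzofuran | c12cc(OCc3ccccc3)c(OCc3ccccc3)cc1O[C@H](c4cc(OC)c(OC)c(OC)c4)[C@H]2C | intermediate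
16 | (2S,3S)-3-methyl-2-(3,4,5-trimethoxyphenyl)-2,3-dihydro-1-benzofuran-5,6-diol | c12cc(O)c(O)cc1O[C@H](c3cc(OC)c(OC)c(OC)c3)[C@H]2C | intermediate
17 | (2S,3S)-3-methyl-2-(3,4,5-trimethoxyphenyl)-2,3-dihydro-1-benzofuran-5,6-dione | O=C1C=C2C(=CC1=O)O[C@H](c1cc(OC)c(OC)c(OC)c1)[C@H]2C | intermediate
18 | diisopropyl (2S,3S,5R)-3-methyl-6-oxo-5-(prop-2-en-1-yl)-2-(3,4,5-trimethoxyphenyl)-2,3,5,6-tetrahydro-1-benzofuran-5-yl borate (not isolated) | C=CC[C@@]1(OB(OC(C)C)OC(C)C)C=C2C(=CC1=O)O[C@H](c1cc(OC)c(OC)c(OC)c1)[C@H]2C | intermediate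
19 | (2S,3S,5R)-5-hydroxy-3-methyl-5-(prop-2-en-1-yl)-2-(3,4,5-trimethoxyphenyl)-2,3-dihydro-1-benzofuran-6(5H)-one | C=CC[C@@]1(O)C=C2C(=CC1=O)O[C@H](c1cc(OC)c(OC)c(OC)c1)[C@H]2C | intermediate
20 | (2S,3S,5R)-5-methoxy-3-methyl-5-(prop-2-en-1-yl)-2-(3,4,5-trimethoxyphenyl)-2,3-dihydro-1-benzofuran-6(5H)-one | C=CC[C@@]1(OC)C=C2C(=CC1=O)O[C@H](c1cc(OC)c(OC)c(OC)c1)[C@H]2C | target

**Count**
Total steps: 10. Longest linear sequence: 8 steps (steps 3 to 10, from diol 7); the arm that carries the carbon skeleton (steps 1, 2 and 6 to 10) has 7.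

**Steps most likely to fail**

Step 9. The flat quinone carbonyl has two sp2 arms, so facial discrimination may be poor; an uncatalysed background addition or reduction of the quinone by the reagent mixture may also compete. The fallback uses known chemistry and sets out from 17: a Barbier allylation with indium metal and allyl bromide (NaI, DMF, rt), the established 1,2-allylation of ortho-quinones and other 1,2-diones. It should add at the same C5 carbonyl without facial control and give 19 together with its C5 epimer, (2S,3S,5S)-5-hydroxy-3-methyl-5-(prop-2-en-1-yl)-2-(3,4,5-trimethoxyphenyl)-2,3-dihydro-1-benzofuran-6(5H)-one F1. The two are diastereomers and would be separated by chromatography, which brings the route back at 19.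

Step 6. The ethylidene quinone methide may tautomerise to the vinylphenol before the ylide reaches it, the benzyl group may pass from sulfur to the phenoxide oxygen, or the facial control of the ylide may erode. The fallback sets out from 3 and forms the same ring by an oxidative [3+2] cycloaddition. Phenol 3 and (E)-1,2,3-trimethoxy-5-(prop-1-en-1-yl)benzene F2 (isoelemicin, from base isomerisation of commercial elemicin) would be treated with PhI(OCOCF3)2 in MeCN at 0 °C. The phenoxonium ion of 3 is attacked at its free ortho carbon by the propenyl β-carbon and the benzylic cation is closed by the phenol oxygen to the trans-dihydrobenzofuran. This gives the racemate, that is 15 with its mirror image (2R,3R)-5,6-bis(benzyloxy)-3-methyl-2-(3,4,5-trimethoxyphenyl)-2,3-dihydro-1-benzofuran F3. Preparative HPLC on a chiral stationary phase brings the route back at 15.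

Step 10. Etherification of the hindered tertiary hydroxyl may be slow, and [3,3] shifts of the allyl group (or an oxy-Cope shift if base is used to force the reaction) may take over. The fallback sets out from 11 and 4, carries the methoxy group from the start and brings in the allyl group last.
- 3-(Benzyloxy)-4-methoxyphenol F4 (purchased) would be condensed with 4 and sodium 4-methylbenzenesulfinate as in step 2 to rac-5-(benzyloxy)-4-methoxy-2-[1-(4-methylphenyl)sulfonylethyl]phenol F5.
- F5 and 11 under the conditions of step 6 should give (2S,3S)-6-(benzyloxy)-5-methoxy-3-methyl-2-(3,4,5-trimethoxyphenyl)-2,3-dihydro-1-benzofuran F6.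
- Hydrogenolysis (H2, Pd/C, EtOAc) should give (2S,3S)-5-methoxy-3-methyl-2-(3,4,5-trimethoxyphenyl)-2,3-dihydro-1-benzofuran-6-ol F7.
- Oxidation of F7 with PhI(OCOCF3)2 in the presence of allyltrimethylsilane (CH2Cl2, −78 °C) should place the allyl group on the methoxy-bearing C5. This oxidative nucleophilic substitution is known for 2-alkoxyarenols of the naphthalene series.
- The product would be 20 with its C5 epimer, (2S,3S,5S)-5-methoxy-3-methyl-5-(prop-2-en-1-yl)-2-(3,4,5-trimethoxyphenyl)-2,3-dihydro-1-benzofuran-6(5H)-one F8, separated by chromatography; the route is rejoined at 20.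

This detour also bypasses quinone 17 and carbinol 19.

**Further compounds**
F1 | step 9 | (2S,3S,5S)-5-hydroxy-3-methyl-5-(prop-2-en-1-yl)-2-(3,4,5-trimethoxyphenyl)-2,3-dihydro-1-benzofuran-6(5H)-one | C=CC[C@]1(O)C=C2C(=CC1=O)O[C@H](c1cc(OC)c(OC)c(OC)c1)[C@H]2C
F2 | step 6 | (E)-1,2,3-trimethoxy-5-(prop-1-en-1-yl)benzene (isoelemicin) | C/C=C/c1cc(OC)c(OC)c(OC)c1
F3 | step 6 | (2R,3R)-5,6-bis(benzyloxy)-3-methyl-2-(3,4,5-trimethoxyphenyl)-2,3-dihydro-1-benzofuran | c12cc(OCc3ccccc3)c(OCc3ccccc3)cc1O[C@@H](c4cc(OC)c(OC)c(OC)c4)[C@@H]2C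
F4 | step 10 | 3-(benzyloxy)-4-methoxyphenol | Oc1ccc(OC)c(OCc2ccccc2)c1
F5 | step 10 | rac-5-(benzyloxy)-4-methoxy-2-[1-(4-methylphenyl)sulfonylethyl]phenol | CC(c1cc(OC)c(OCc2ccccc2)cc1O)S(=O)(=O)c1ccc(C)cc1
F6 | step 10 | (2S,3S)-6-(benzyloxy)-5-methoxy-3-methyl-2-(3,4,5-trimethoxyphenyl)-2,3-dihydro-1-benzofuran | c12cc(OC)c(OCc3ccccc3)cc1O[C@H](c4cc(OC)c(OC)c(OC)c4)[C@H]2C
F7 | step 10 | (2S,3S)-5-methoxy-3-methyl-2-(3,4,5-trimethoxyphenyl)-2,3-dihydro-1-benzofuran-6-ol | c12cc(OC)c(O)cc1O[C@H](c3cc(OC)c(OC)c(OC)c3)[C@H]2C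
F8 | step 10 | (2S,3S,5S)-5-methoxy-3-methyl-5-(prop-2-en-1-yl)-2-(3,4,5-trimethoxyphenyl)-2,3-dihydro-1-benzofuran-6(5H)-one | C=CC[C@]1(OC)C=C2C(=CC1=O)O[C@H](c1cc(OC)c(OC)c(OC)c1)[C@H]2C
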